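## Structural features

The target is a 1-aryltetralin. Ring A is the 6,7-dimethoxybenzo ring, ring B the saturated ring C1–C2–C3–C4–C4a–C8a, and ring C a 3,4-dimethoxyphenyl group on C1; C2 and C3 each carry a methoxymethyl group. C1, C2 and C3 are contiguous stereocentres, all S: ring C on C1 is cis to the C2 methoxymethyl group, and the C2 and C3 groups are trans. This 1,2-cis-2,3-trans pattern holds ring C pseudoaxial; a cationic closure of ring B is expected to give 1,2-trans instead, so C1 relative to C2 is the real difficulty. No stereocentre adjoins a carbonyl group in the target, so nothing can be corrected by equilibration at the end, and C1 is a doubly benzylic methine that must not be ionised or oxidised once set. The only functional groups are six methyl ethers; the two electron-rich arenes are sensitive to strong Lewis acids, oxidants and electrophiles but otherwise robust. Without ring C the molecule has a twofold axis: in the trans-2,3-disubstituted ring A/ring B core, the C1 and C4 methylene groups are homotopic, as are the C2 and C3 substituents. The key step exploits this: the one C1–H bond of ring B that lies cis to the C2 substituent is replaced by the C1–aryl bond under the direction of a carboxamide on C2, which sets C1 relative to C2/C3 and breaks the symmetry in one operation.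

## Logic of the disconnections

14 to 13: the two alkyl O–CH3 bonds on the C2 and C3 side chains are cut. Ethers are inert end groups, so they are made last. The forward step is a double O-methylation of two primary hydroxyl groups with no stereocentre at risk.

13 to 11 (through 12): the two CH2–OH carbons are traced back to the C2 carboxamide and the C3 ester of 11, with the N–Boc bond of 12 as the only added bond. This keeps a carboxyl-derived director on C2 until C1 has been set, and both side-chain carbons are already in place. The forward reduction must be faster than enolisation at C2, which is now flanked by the cis aryl group.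

11 to 9 and 10: the C1–C1′ bond between ring B and ring C is cut. This is the key disconnection. It removes ring C and the C1 stereocentre together and returns to a compound whose carbon skeleton is twofold-symmetric, with ring C bought as 10. The route in one sentence: a directed C–H arylation of the benzylic C1 methylene of 9 with 10. That sentence does not describe a ring B closure from a dibenzylbutane-type precursor. The forward step must replace only the C1–H cis to the C2 carbonyl, must not touch C3–H or C4–H, and must not epimerise C2 or C3.

9 to 5 and 6 (through 8 and 7): the amide C–N bond and the ester O–CH3 bond are cut. Because 5 has a twofold axis its two carboxyl groups are homotopic, so placing one director needs no selectivity; passage through 7 guarantees that 6 is acylated once only. The forward step requires that the trans-fused 7 does not isomerise to the cis-fused form.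

5 to 1 and 2 (through 4 and 3): the C1–C2 and C3–C4 bonds of ring B are cut, together with the ester bonds to the auxiliary. Ring B and both C2/C3 stereocentres then arise in one operation from a four-carbon chain and a bis-electrophile. The auxiliary in 1 must impose the same facial sense at both enolate carbons, and ring closure of 3 must outrun intermolecular alkylation.

## Other disconnections considered

Alternative 1: cut C1–C8a, closing ring B by attack of ring A on a C1 benzylic cation; this is the first plan that comes to mind. Forward: aldol union of the ring A and ring C halves on a butyrolactone gives carbinol A1; acid-induced ionisation and Friedel–Crafts closure give lactone A2, which is then reduced and methylated. Ground: in the cyclisation the trans-lactone holds C2/C3 diequatorial and ring A should attack so that ring C ends pseudo-equatorial and trans to C2. A2 is therefore expected in the 1,2-trans series, the C1 epimer of what 14 needs, and a diaryl methine with no adjacent carbonyl offers no handle for correction. The chosen plan sets C1 by a mechanism that is intrinsically cis.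

Alternative 2: cut C1–C2 and C3–C4 together as a [4+2] cycloaddition. Forward: irradiation of benzophenone A3 gives a hydroxy-o-quinodimethane that is trapped by a fumarate diester, giving carbinol A4 with ring B and the 2,3-trans diester in one step; benzylic deoxygenation, reduction and methylation follow. Ground: ring B is made quickly, but C1 arrives as a tertiary carbinol and its final configuration is set only in the deoxygenation. Hydride transfer to the diaryl cation should occur axially and anti to the axial C2–H, which again leads to 1,2-trans. Absolute control would also need an auxiliary on a non-chelating dienophile in a photochemical step. The chosen route fixes C2/C3 by an auxiliary in a ground-state alkylation and C1 by chelate geometry.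

Alternative 3: remove the C1–H and C2–H bonds, that is, set C1 and C2 by hydrogenation of the C1=C2 bond of dihydronaphthalene A5, itself assembled by cross-coupling of ring C to an enol triflate of a ring A/ring B keto ester. Forward key step: syn addition of H2. Ground: syn addition secures 1,2-cis, but the only resident stereocentre, C3, should steer an undirected catalyst to the face opposite its substituent and give the all-cis isomer A6. The target needs addition syn to the C3 group, which is attainable only by hydroxyl direction on a tetrasubstituted styrene in the corresponding diol. C3 would also have to be carried in enantiopure form through stages where it is allylic and alpha to an ester. This means more steps and a weaker stereochemical argument; it is kept as the fallback for the key step.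

Key step: step 5

Assumption: 2 is taken as a purchasable building block (otherwise one step from 1,2-dimethoxybenzene by double bromomethylation), and the (−)-menthyl auxiliary is taken to induce the same (S,S) sense with 2 as in the analogous ring closure with bromochloromethane; if the sense were reversed, the (+)-menthyl ester of succinic acid would be used instead.

## Steps

Step 1
Reactants: 1 (−)-dimenthyl succinate, bis[(1R,2S,5R)-2-isopropyl-5-methylcyclohexyl] butanedioate; 2 1,2-bis(bromomethyl)-4,5-dimethoxybenzene
Product: 4 bis[(1R,2S,5R)-2-isopropyl-5-methylcyclohexyl] (2S,3S)-6,7-dimethoxy-1,2,3,4-tetrahydronaphthalene-2,3-dicarboxylate, via monobenzylated succinate enolate 3 (not isolated)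
Conditions: LiTMP (2.2 equiv), THF, −78 °C; then 2 (1.0 equiv, slow addition), −78 °C → rt; crystallisation
Reagents that add atoms: none
Why: Auxiliary-controlled double alkylation of a chiral succinate dienolate with a 1,4-bis-electrophile: the first C-benzylation gives enolate 3, whose remaining enolate carbon closes ring B by 6-exo-tet displacement. Each menthyl group shields the same face of its own enolate carbon, so C2 and C3 should both be set S and trans, and crystallisation should bring 4 to diastereomeric purity.

Step 2
Reactants: 4
Product: 5 (2S,3S)-6,7-dimethoxy-1,2,3,4-tetrahydronaphthalene-2,3-dicarboxylic acid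
Conditions: KOH, EtOH/H2O, reflux; then aq. HCl
Reagents that add atoms: potassium hydroxide, [K+].[OH-] (the hydroxide oxygen ends in each carboxyl group)
Why: Saponification of the two hindered secondary esters; a carboxylate once formed resists alpha-deprotonation and the trans-diequatorial arrangement is the thermodynamic one, so C2/C3 should be retained and the menthol is recovered.

Step 3
Reactants: 5; 6 8-aminoquinoline
Product: 8 (2S,3S)-6,7-dimethoxy-3-(quinolin-8-ylcarbamoyl)-1,2,3,4-tetrahydronaphthalene-2-carboxylic acid, via trans-fused cyclic anhydride 7 (not isolated)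
Conditions: TFAA, CH2Cl2, 0 °C → rt, then evaporation; 6 (1.05 equiv), THF, rt → 40 °C
Reagents that add atoms: none
Why: Dehydration of a 1,2-diacid to its cyclic anhydride followed by ring-opening aminolysis; the twofold axis of 5 and 7 makes the two carbonyl groups homotopic, so exactly one directing amide is installed and only one product is possible.

Step 4
Reactants: 8
Product: 9 methyl (2S,3S)-6,7-dimethoxy-3-(quinolin-8-ylcarbamoyl)-1,2,3,4-tetrahydronaphthalene-2-carboxylate
Conditions: TMSCHN2, PhMe/MeOH, 0 °C → rt
Reagents that add atoms: trimethylsilyldiazomethane, C[Si](C)(C)C=[N+]=[N-]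
Why: Methyl esterification of a carboxylic acid with a diazoalkane under neutral conditions; no base is present, so the amide N–H and both alpha-stereocentres are untouched.

Step 5
Reactants: 9; 10 4-iodo-1,2-dimethoxybenzene
Product: 11 methyl (2S,3S,4S)-4-(3,4-dimethoxyphenyl)-6,7-dimethoxy-3-(quinolin-8-ylcarbamoyl)-1,2,3,4-tetrahydronaphthalene-2-carboxylate (in target numbering: aryl on C1, amide on C2, ester on C3)
Conditions: Pd(OAc)2 (10 mol %), AgOAc (2 equiv), (BnO)2PO2H (20 mol %), 10 (3 equiv), t-AmOH, 110 °C
Reagents that add atoms: none
Why: This is an 8-aminoquinoline-directed, palladium-catalysed beta-C(sp3)–H arylation of a benzylic ring methylene. The deprotonated amide nitrogen and the quinoline nitrogen bind divalent palladium as a planar N,N-chelate, and carboxylate-assisted concerted metalation–deprotonation at C1 gives a five-membered palladacycle (Pd–N–C(O)–C2–C1) fused to ring B. Oxidative addition of 10 gives an aryl tetravalent palladium species, C1–aryl reductive elimination proceeds with retention at C1, and AgOAc removes iodide and returns the palladium diacetate catalyst. The closest known reaction type is the cis-selective arylation of cycloalkanecarboxamides and of benzylic methylene groups bearing this auxiliary; the step closes no ring in the product. The new stereocentre C1 is controlled by C2: the rigid chelate can reach only the C1–H on the face of ring B that carries the C2 carbonyl, because a trans-fused palladacycle would need a C(O)–C2–C1–Pd torsion that the planar amidate cannot adopt, so the aryl group arrives cis to the C2 carbonyl and, with C2/C3 already trans, the 1S,2S,3S triad results. Site selectivity is needed against C3–H and C4–H: C1 is the only beta-methylene, C3–H is a hindered methine whose palladation would give a tertiary alkylpalladium, and C4–H would need a six-membered palladacycle; with a single beta-methylene, over-arylation is excluded. The aryl group ends pseudoaxial on ring B, which avoids peri strain with C8–H, and the weakly basic silver acetate medium should leave the alpha-centres C2 and C3 unepimerised.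

Step 6
Reactants: 11
Product: 12 methyl (2S,3S,4S)-3-[(tert-butoxycarbonyl)(quinolin-8-yl)carbamoyl]-4-(3,4-dimethoxyphenyl)-6,7-dimethoxy-1,2,3,4-tetrahydronaphthalene-2-carboxylate
Conditions: Boc2O (4 equiv), DMAP (0.5 equiv), MeCN, 50 °C
Reagents that add atoms: di-tert-butyl dicarbonate, CC(C)(C)OC(=O)OC(=O)OC(C)(C)C
Why: N-Acylation of the secondary amide gives a twisted N-acyl carbamate, the standard activation of this auxiliary for cleavage; the conditions are not basic enough to enolise C2 or C3.

Step 7
Reactants: 12
Product: 13 [(1S,2S,3S)-1-(3,4-dimethoxyphenyl)-6,7-dimethoxy-1,2,3,4-tetrahydronaphthalene-2,3-diyl]dimethanol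
Conditions: LiBH4 (excess), THF/MeOH, 0 °C → rt
Reagents that add atoms: none
Why: Hydride reduction: the activated exocyclic acyl group is attacked with loss of the carbamate anion and the resulting aldehyde is reduced at once, while the methyl ester is reduced in parallel; reduction should outpace enolisation, so all three stereocentres are carried through unchanged.

Step 8
Reactants: 13
Product: 14 (1S,2S,3S)-1-(3,4-dimethoxyphenyl)-6,7-dimethoxy-2,3-bis(methoxymethyl)-1,2,3,4-tetrahydronaphthalene (target)
Conditions: NaH, MeI, THF/DMF, 0 °C → rt
Reagents that add atoms: iodomethane, CI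
Why: Williamson ether synthesis on both primary alkoxides; no acidic C–H or epimerisable centre remains in 13.

## Compound list

1 | (−)-dimenthyl succinate, bis[(1R,2S,5R)-2-isopropyl-5-methylcyclohexyl] butanedioate | CC(C)[C@@H]1CC[C@@H](C)C[C@H]1OC(=O)CCC(=O)O[C@@H]1C[C@H](C)CC[C@H]1C(C)C | starting material
2 | 1,2-bis(bromomethyl)-4,5-dimethoxybenzene | COc1cc(CBr)c(CBr)cc1OC | starting material
3 | bis[(1R,2S,5R)-2-isopropyl-5-methylcyclohexyl] (2S)-2-[2-(bromomethyl)-4,5-dimethoxybenzyl]butanedioate (drawn as the neutral ester; present in the flask as its lithium enolate) | COc1cc(CBr)c(C[C@@H](CC(=O)O[C@@H]2C[C@H](C)CC[C@H]2C(C)C)C(=O)O[C@@H]2C[C@H](C)CC[C@H]2C(C)C)cc1OC | intermediate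
4 | bis[(1R,2S,5R)-2-isopropyl-5-methylcyclohexyl] (2S,3S)-6,7-dimethoxy-1,2,3,4-tetrahydronaphthalene-2,3-dicarboxylate | CC(C)[C@@H]1CC[C@@H](C)C[C@H]1OC(=O)[C@H]1Cc2cc(OC)c(OC)cc2C[C@@H]1C(=O)O[C@@H]1C[C@H](C)CC[C@H]1C(C)C | intermediate
5 | (2S,3S)-6,7-dimethoxy-1,2,3,4-tetrahydronaphthalene-2,3-dicarboxylic acid | OC(=O)[C@H]1Cc2cc(OC)c(OC)cc2C[C@@H]1C(O)=O | intermediate
6 | 8-aminoquinoline | Nc1cccc2cccnc12 | starting material
7 | (3aS,9aS)-6,7-dimethoxy-3a,4,9,9a-tetrahydronaphtho[2,3-c]furan-1,3-dione (trans-fused anhydride) | O=C1OC(=O)[C@H]2Cc3cc(OC)c(OC)cc3C[C@H]12 | intermediate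
8 | (2S,3S)-6,7-dimethoxy-3-(quinolin-8-ylcarbamoyl)-1,2,3,4-tetrahydronaphthalene-2-carboxylic acid | OC(=O)[C@H]1Cc2cc(OC)c(OC)cc2C[C@@H]1C(=O)Nc1cccc2cccnc12 | intermediate
9 | methyl (2S,3S)-6,7-dimethoxy-3-(quinolin-8-ylcarbamoyl)-1,2,3,4-tetrahydronaphthalene-2-carboxylate | COC(=O)[C@H]1Cc2cc(OC)c(OC)cc2C[C@@H]1C(=O)Nc1cccc2cccnc12 | intermediate
10 | 4-iodo-1,2-dimethoxybenzene | COc1ccc(I)cc1OC | starting material
11 | methyl (2S,3S,4S)-4-(3,4-dimethoxyphenyl)-6,7-dimethoxy-3-(quinolin-8-ylcarbamoyl)-1,2,3,4-tetrahydronaphthalene-2-carboxylate | COC(=O)[C@H]1Cc2cc(OC)c(OC)cc2[C@H](c2ccc(OC)c(OC)c2)[C@@H]1C(=O)Nc1cccc2cccnc12 | intermediate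
12 | methyl (2S,3S,4S)-3-[(tert-butoxycarbonyl)(quinolin-8-yl)carbamoyl]-4-(3,4-dimethoxyphenyl)-6,7-dimethoxy-1,2,3,4-tetrahydronaphthalene-2-carboxylate | COC(=O)[C@H]1Cc2cc(OC)c(OC)cc2[C@H](c2ccc(OC)c(OC)c2)[C@@H]1C(=O)N(C(=O)OC(C)(C)C)c1cccc2cccnc12 | intermediate
13 | [(1S,2S,3S)-1-(3,4-dimethoxyphenyl)-6,7-dimethoxy-1,2,3,4-tetrahydronaphthalene-2,3-diyl]dimethanol | OC[C@H]1Cc2cc(OC)c(OC)cc2[C@H](c2ccc(OC)c(OC)c2)[C@@H]1CO | intermediate
14 | (1S,2S,3S)-1-(3,4-dimethoxyphenyl)-6,7-dimethoxy-2,3-bis(methoxymethyl)-1,2,3,4-tetrahydronaphthalene | COC[C@H]1Cc2cc(OC)c(OC)cc2[C@H](c2ccc(OC)c(OC)c2)[C@@H]1COC | target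

## Step count and least certain steps

Total step count: 8. Longest linear sequence: 8 steps (1/2 → 4 → 5 → 8 → 9 → 11 → 12 → 13 → 14); 6 and 10 enter as purchased reagents.

Step 5 (key step). Palladation of the hindered secondary benzylic C–H may be slow, so that the catalyst decomposes before conversion. At 110 °C the alpha-centres C2 and C3 may enolise, the amide nitrogen may cyclise onto the neighbouring ester to form an imide, or the acidic C3–H may be palladated reversibly. The fallback leaves C–H activation altogether; it sets out from 4 and comes back at 13. Benzylic oxidation of 4 (DDQ, aqueous dioxane; C1 and C4 are homotopic, so one ketone results) would give the beta-keto ester bis(menthyl) (3S)-6,7-dimethoxy-1-oxo-1,2,3,4-tetrahydronaphthalene-2,3-dicarboxylate F1. Enol triflation (NaH, PhNTf2) would give the C1 enol triflate F2. Suzuki coupling with 3,4-dimethoxyphenylboronic acid (Pd(PPh3)4, K3PO4, kept mild because C3 is then the only stereocentre and is alpha to an ester) would give the 1-aryl-3,4-dihydronaphthalene diester F3, and DIBAL-H would give the 1-aryl-3,4-dihydronaphthalene-2,3-dimethanol F4. Hydroxyl-directed hydrogenation of F4 with [Ir(cod)(PCy3)(py)]PF6 and H2 should deliver both hydrogens to C1=C2 on the face of the C3 hydroxymethyl group. This leaves the C2 group trans to C3 and ring C cis to the C2 group, which is 13.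

Step 1. Intermolecular alkylation of 3 by a second dianion (oligomers), incomplete facial control by the menthyl groups, or the opposite sense of induction would lower the supply or the purity of 4. The fallback replaces auxiliary control by catalytic desymmetrisation; it sets out from 2 and comes back at 9, so steps 2 to 4 are not needed. Generation of the o-quinodimethane from 2 (NaI, DMF) in the presence of maleic anhydride would give the meso cis-fused anhydride F5. Methanolysis catalysed by the modified cinchona alkaloid (DHQD)2AQN, or its pseudoenantiomer, whichever delivers the required sense, would give the cis hemiester (2S,3R)-6,7-dimethoxy-3-(methoxycarbonyl)-1,2,3,4-tetrahydronaphthalene-2-carboxylic acid F6. Epimerisation of the ester-bearing carbon (NaOMe, MeOH) would give the trans hemiester F7, and amide coupling of F7 with 6 (oxalyl chloride, then 6) would give 9.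

Step 3. The trans-fused anhydride 7 may isomerise to the more stable cis-fused anhydride by enolisation while acid is present, which would scramble C2/C3, and the weakly nucleophilic 6 may open it slowly. The fallback avoids the anhydride; it sets out from 5 and comes back at 9. Fischer esterification (MeOH, catalytic H2SO4) would give dimethyl (2S,3S)-6,7-dimethoxy-1,2,3,4-tetrahydronaphthalene-2,3-dicarboxylate F8. Mono-aminolysis with the aluminium amide from AlMe3 and 6 (one equivalent; statistical, with unreacted diester recycled) would give 9 directly.

Step 7. Hydride may attack the carbamate carbonyl instead of the hindered acyl group next to the cis aryl ring, which would return 11, and the transient C2 aldehyde may epimerise before it is reduced. The fallback separates cleavage from reduction; it sets out from 12 and comes back at 13. LiOH/H2O2 in THF/H2O at 0 °C would cleave the activated amide to (1S,2S,3S)-1-(3,4-dimethoxyphenyl)-6,7-dimethoxy-3-(methoxycarbonyl)-1,2,3,4-tetrahydronaphthalene-2-carboxylic acid F9, and LiAlH4 in THF would reduce acid and ester to 13 without passing through a free aldehyde.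

## Further compounds

F1 | step 5 | bis[(1R,2S,5R)-2-isopropyl-5-methylcyclohexyl] (3S)-6,7-dimethoxy-1-oxo-1,2,3,4-tetrahydronaphthalene-2,3-dicarboxylate (C2 not fixed, beta-keto ester) | CC(C)[C@@H]1CC[C@@H](C)C[C@H]1OC(=O)[C@H]1Cc2cc(OC)c(OC)cc2C(=O)C1C(=O)O[C@@H]1C[C@H](C)CC[C@H]1C(C)C
F2 | step 5 | bis[(1R,2S,5R)-2-isopropyl-5-methylcyclohexyl] (3S)-6,7-dimethoxy-1-[(trifluoromethylsulfonyl)oxy]-3,4-dihydronaphthalene-2,3-dicarboxylate | CC(C)[C@@H]1CC[C@@H](C)C[C@H]1OC(=O)[C@H]1Cc2cc(OC)c(OC)cc2C(OS(=O)(=O)C(F)(F)F)=C1C(=O)O[C@@H]1C[C@H](C)CC[C@H]1C(C)C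
F3 | step 5 | bis[(1R,2S,5R)-2-isopropyl-5-methylcyclohexyl] (3S)-1-(3,4-dimethoxyphenyl)-6,7-dimethoxy-3,4-dihydronaphthalene-2,3-dicarboxylate | CC(C)[C@@H]1CC[C@@H](C)C[C@H]1OC(=O)[C@H]1Cc2cc(OC)c(OC)cc2C(c2ccc(OC)c(OC)c2)=C1C(=O)O[C@@H]1C[C@H](C)CC[C@H]1C(C)C
F4 | step 5 | [(3S)-1-(3,4-dimethoxyphenyl)-6,7-dimethoxy-3,4-dihydronaphthalene-2,3-diyl]dimethanol | OC[C@H]1Cc2cc(OC)c(OC)cc2C(c2ccc(OC)c(OC)c2)=C1CO
F5 | step 1 | (3aR,9aS)-6,7-dimethoxy-3a,4,9,9a-tetrahydronaphtho[2,3-c]furan-1,3-dione (cis-fused, meso) | O=C1OC(=O)[C@H]2Cc3cc(OC)c(OC)cc3C[C@@H]12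
F6 | step 1 | (2S,3R)-6,7-dimethoxy-3-(methoxycarbonyl)-1,2,3,4-tetrahydronaphthalene-2-carboxylic acid | COC(=O)[C@@H]1Cc2cc(OC)c(OC)cc2C[C@@H]1C(O)=O
F7 | step 1 | (2S,3S)-6,7-dimethoxy-3-(methoxycarbonyl)-1,2,3,4-tetrahydronaphthalene-2-carboxylic acid | COC(=O)[C@H]1Cc2cc(OC)c(OC)cc2C[C@@H]1C(O)=O
F8 | step 3 | dimethyl (2S,3S)-6,7-dimethoxy-1,2,3,4-tetrahydronaphthalene-2,3-dicarboxylate | COC(=O)[C@H]1Cc2cc(OC)c(OC)cc2C[C@@H]1C(=O)OC
F9 | step 7 | (1S,2S,3S)-1-(3,4-dimethoxyphenyl)-6,7-dimethoxy-3-(methoxycarbonyl)-1,2,3,4-tetrahydronaphthalene-2-carboxylic acid | COC(=O)[C@H]1Cc2cc(OC)c(OC)cc2[C@H](c2ccc(OC)c(OC)c2)[C@@H]1C(O)=O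
A1 | alternative 1 | (3R,4S)-4-(3,4-dimethoxybenzyl)-3-[(3,4-dimethoxyphenyl)(hydroxy)methyl]dihydrofuran-2(3H)-one (carbinol centre not fixed) | COc1ccc(C[C@@H]2COC(=O)[C@H]2C(O)c2ccc(OC)c(OC)c2)cc1OC
A2 | alternative 1 | 1-(3,4-dimethoxyphenyl)-6,7-dimethoxytetralin 2,3-trans-fused lactone with carbonyl on C2, (1R,2S,3S) in tetralin numbering (1,2-trans) | COc1ccc(cc1OC)[C@@H]2c3cc(OC)c(OC)cc3C[C@@H]3COC(=O)[C@@H]23
A3 | alternative 2 | (4,5-dimethoxy-2-methylphenyl)(3,4-dimethoxyphenyl)methanone | COc1ccc(cc1OC)C(=O)c1cc(OC)c(OC)cc1C
A4 | alternative 2 | dimethyl (1S,2R,3S)-1-(3,4-dimethoxyphenyl)-1-hydroxy-6,7-dimethoxy-1,2,3,4-tetrahydronaphthalene-2,3-dicarboxylate (2,3-trans, hydroxyl cis to the C2 ester; one enantiomer drawn) | COC(=O)[C@H]1Cc2cc(OC)c(OC)cc2[C@@](O)(c2ccc(OC)c(OC)c2)[C@@H]1C(=O)OC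
A5 | alternative 3 | (3S)-1-(3,4-dimethoxyphenyl)-6,7-dimethoxy-2,3-bis(methoxymethyl)-3,4-dihydronaphthalene | COC[C@H]1Cc2cc(OC)c(OC)cc2C(c2ccc(OC)c(OC)c2)=C1COC
A6 | alternative 3 | (1R,2R,3S)-1-(3,4-dimethoxyphenyl)-6,7-dimethoxy-2,3-bis(methoxymethyl)-1,2,3,4-tetrahydronaphthalene (all-cis) | COC[C@H]1Cc2cc(OC)c(OC)cc2[C@@H](c2ccc(OC)c(OC)c2)[C@H]1COC
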